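**Strategy**

The trimer is cut at both methylene bridges into butyrylphloroglucinol (ring B), propionylfilicinic acid (ring C) and acetylfilicinic acid (ring A). Everything rests on making ring A by inserting a two-carbon unit into a cyclobutenone. A magnesiated dioxinone (masked acetylketene anion) adds to 3-ethoxy-4,4-dimethylcyclobut-2-en-1-one; strain-driven ring opening and Claisen closure then join, in one flask, the ring-A carbonyl carbon to the acetyl-bearing carbon and the adjacent enol carbon to the CMe2 carbon. The step exploits the quaternary CMe2 carbon of ring A, flanked by two oxygenated carbons, which is preset in the four-membered ring. Two Mannich-type bridgings complete the trimer.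

Key step: step 3

Remark: the β-triketone rings are written in the enol form used for the target; their tautomers are the same compounds. Compounds 12 and 14 are taken as commercial.

**Route**

Step 1
Reactants: 1 isobutyryl chloride; 2 ethoxyacetylene
Product: 4 3-ethoxy-4,4-dimethylcyclobut-2-en-1-one, via dimethylketene 3 (not isolated)
Conditions: Et3N, Et2O, 0 °C → reflux
Reagents that add atoms: none
Why: Et3N dehydrohalogenates 1 to dimethylketene, whose [2+2] cycloaddition with the ynol ether joins the ketene carbonyl carbon to the unsubstituted alkyne carbon and should give the 3-alkoxycyclobutenone (ketene–alkyne [2+2] cycloaddition).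

Step 2
Reactants: 5 2,2,6-trimethyl-4H-1,3-dioxin-4-one
Product: 6 5-iodo-2,2,6-trimethyl-4H-1,3-dioxin-4-one
Conditions: NIS, AcOH, rt
Reagents that add atoms: N-iodosuccinimide (O=C1CCC(=O)N1I)
Why: C5 is the nucleophilic β-carbon of the enol ether of the dioxinone and should be iodinated selectively (electrophilic halogenation of a vinylogous carbonate).

Step 3
Reactants: 6 5-iodo-2,2,6-trimethyl-4H-1,3-dioxin-4-one; 4 3-ethoxy-4,4-dimethylcyclobut-2-en-1-one
Product: 11 acetylfilicinic acid (2-acetyl-3,5-dihydroxy-4,4-dimethylcyclohexa-2,5-dien-1-one), via magnesiated dioxinone 7 (not isolated), via cyclobutenoxide adduct 8 (not isolated), via ring-opened dienolate 9 (not isolated), via ethyl ether 10 (not isolated)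
Conditions: i-PrMgCl·LiCl, THF, −30 °C; 4, −30 → 60 °C; then 3 M HCl, 50 °C
Reagents that add atoms: water (O)
Why: Proposed new method: iodine–magnesium exchange turns 6 into the vinyl Grignard 7 (a masked acetylketene anion), which adds 1,2 to the strained carbonyl of 4 and so joins the ring carbonyl carbon to the acetyl-bearing carbon; the cyclobutenoxide 8 then opens by oxyanion-accelerated conrotatory 4π ring opening across the C(=O)–CMe2 bond, and the CMe2 terminus of dienolate 9 attacks the dioxinone carbonyl, which collapses with loss of acetone to unveil the acetyl group and the 1,3-dione. The closest known reaction types are the ring expansion of 1,2-adducts of cyclobutenones through electrocyclic opening (Moore type) and the benzannulation of lithium ynolates with vinylketenes, which forms the same two bonds through a 3-oxidodienylketene. The six-membered ring closes by a 6-(enolendo)-exo-trig Claisen acylation or, should acetone leave first, by 6π electrocyclization of the acylketene; no stereocenter is formed. The step needs 1,2- and not 1,4-addition, which the hard magnesium reagent and the strained, non-enolizable ketone favour, and it needs the dioxinonyl group cis to the enol ether carbon in 9, which the outward rotation of the oxido substituent secures. Closure through carbon is enforced because attack by the enolate oxygen or by its α-carbon would give four-membered rings. Aqueous HCl then hydrolyses the vinylogous ester 10 to 11.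

Step 4
Reactants: 12 flopropione (2′,4′,6′-trihydroxypropiophenone)
Product: 13 propionylfilicinic acid (3,5-dihydroxy-4,4-dimethyl-2-propanoylcyclohexa-2,5-dien-1-one)
Conditions: MeI (2.2 equiv), NaOMe, MeOH, 0 °C → rt; then dilute HCl
Reagents that add atoms: iodomethane (CI)
Why: Twofold C-methylation of the phloroglucinol polyanion at one ring carbon dearomatizes the ring to the acylfilicinic acid (classical base-mediated C-alkylation of acylphloroglucinols).

Step 5
Reactants: 13 propionylfilicinic acid; 14 butyrylphloroglucinol (2′,4′,6′-trihydroxybutyrophenone, 3 equiv)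
Product: 16 methylene-bridged dimer of rings C and B, via Mannich base 15 (not isolated)
Conditions: Me2N=CH2+ I− (1.0 equiv), MeCN, 0 °C → rt; then 14, 80 °C
Reagents that add atoms: N,N-dimethylmethyleneiminium iodide (C=[N+](C)C.[I-])
Why: Aminomethylation at the only free ring carbon of 13 and thermal loss of dimethylamine should give a methylene-trione acceptor that the excess of 14 traps at one of its two equivalent free positions (Mannich reaction followed by elimination–Michael addition).

Step 6
Reactants: 11 acetylfilicinic acid; 16 methylene-bridged dimer of rings C and B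
Product: 18 target trimer, via Mannich base 17 (not isolated)
Conditions: Me2N=CH2+ I− (1.0 equiv), MeCN, 0 °C → rt; then 16, 60 °C
Reagents that add atoms: N,N-dimethylmethyleneiminium iodide (C=[N+](C)C.[I-])
Why: The same Mannich/elimination–Michael sequence should deliver the ring-A methylene acceptor to the single remaining free carbon of ring B in 16.

**Compound list**

1 | isobutyryl chloride | CC(C)C(=O)Cl | starting material
2 | ethoxyacetylene | CCOC#C | starting material
3 | dimethylketene | CC(C)=C=O | intermediate
4 | 3-ethoxy-4,4-dimethylcyclobut-2-en-1-one | CCOC1=CC(=O)C1(C)C | intermediate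
5 | 2,2,6-trimethyl-4H-1,3-dioxin-4-one | CC1=CC(=O)OC(C)(C)O1 | starting material
6 | 5-iodo-2,2,6-trimethyl-4H-1,3-dioxin-4-one | CC1=C(I)C(=O)OC(C)(C)O1 | intermediate
7 | 5-(chloromagnesio)-2,2,6-trimethyl-4H-1,3-dioxin-4-one | CC1=C([Mg]Cl)C(=O)OC(C)(C)O1 | intermediate
8 | chloromagnesium 3-ethoxy-4,4-dimethyl-1-(2,2,6-trimethyl-4-oxo-4H-1,3-dioxin-5-yl)cyclobut-2-en-1-olate (racemic) | CCOC1=CC(O[Mg]Cl)(C2=C(C)OC(C)(C)OC2=O)C1(C)C | intermediate
9 | chloromagnesium dienolate, 3-ethoxy-4-methyl-1-(2,2,6-trimethyl-4-oxo-4H-1,3-dioxin-5-yl)penta-1,3-dien-1-olate, dioxinonyl cis to the enol ether carbon | CCOC(=C(C)C)/C=C(O[Mg]Cl)\C1=C(C)OC(C)(C)OC1=O | intermediate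
10 | 2-acetyl-5-ethoxy-3-hydroxy-4,4-dimethylcyclohexa-2,5-dien-1-one | CCOC1=CC(=O)C(C(C)=O)=C(O)C1(C)C | intermediate
11 | acetylfilicinic acid, 2-acetyl-3,5-dihydroxy-4,4-dimethylcyclohexa-2,5-dien-1-one | CC(=O)C1=C(O)C(C)(C)C(O)=CC1=O | intermediate
12 | flopropione, 1-(2,4,6-trihydroxyphenyl)propan-1-one | CCC(=O)c1c(O)cc(O)cc1O | starting material
13 | propionylfilicinic acid, 3,5-dihydroxy-4,4-dimethyl-2-propanoylcyclohexa-2,5-dien-1-one | CCC(=O)C1=C(O)C(C)(C)C(O)=CC1=O | intermediate
14 | butyrylphloroglucinol, 1-(2,4,6-trihydroxyphenyl)butan-1-one | CCCC(=O)c1c(O)cc(O)cc1O | starting material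
15 | 2-[(dimethylamino)methyl]-3,5-dihydroxy-4,4-dimethyl-6-propanoylcyclohexa-2,5-dien-1-one hydroiodide | CCC(=O)C1=C(O)C(C)(C)C(O)=C(C[NH+](C)C)C1=O.[I-] | intermediate
16 | 2-[(3-butanoyl-2,4,6-trihydroxyphenyl)methyl]-3,5-dihydroxy-4,4-dimethyl-6-propanoylcyclohexa-2,5-dien-1-one | CCCC(=O)c1c(O)cc(O)c(CC2=C(O)C(C)(C)C(O)=C(C(=O)CC)C2=O)c1O | intermediate
17 | 2-acetyl-6-[(dimethylamino)methyl]-3,5-dihydroxy-4,4-dimethylcyclohexa-2,5-dien-1-one hydroiodide | CC(=O)C1=C(O)C(C)(C)C(O)=C(C[NH+](C)C)C1=O.[I-] | intermediate
18 | target: butyrylphloroglucinol ring B carrying, through CH2 groups at its two remaining ring carbons, the acetylfilicinic acid ring A and the propionylfilicinic acid ring C | CCCC(=O)c1c(O)c(CC2=C(O)C(C)(C)C(O)=C(C(C)=O)C2=O)c(O)c(CC2=C(O)C(C)(C)C(O)=C(C(=O)CC)C2=O)c1O | target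

**Summary**

Total step count: 6. Longest linear sequence: 3 steps (step 1 → step 3 → step 6; the branches through step 2 and through steps 4 and 5 are equally long).

**Steps most likely to fail**

1. Step 3. The stabilised vinyl Grignard 7 may add too slowly to the vinylogous ester carbonyl and decompose by β-elimination first. Alternatively the chloromagnesium alkoxide 8 may open sluggishly, so that acid work-up leads to 1,3-carbonyl transposition with loss of ethanol instead of ring expansion. The fallback uses known chemistry, sets out from 4 (with 2) and comes back at 11. Heating 4 with ethoxyacetylene 2 in toluene at 80–110 °C (Danheiser benzannulation: vinylketene formation, [2+2] with the ynol ether, 4π opening, 6π closure) should give 3,5-diethoxy-6,6-dimethylcyclohexa-2,4-dien-1-one F1. Hydrolysis of both enol ethers with 3 M HCl in THF should give filicinic acid F2. C-acetylation of F2 with Ac2O and BF3·OEt2 should give 11.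

2. Step 6. Filicinic units may exchange between methylene bridges by retro-Michael cleavage and recombination, and the ring-A acceptor may self-condense, which would lead to symmetrical oligomers; the free carbon of ring B in 16 is also a hindered nucleophile. The fallback reverses the polarity, sets out from 16 and comes back at 18. Aminomethylation of the free ring-B carbon of 16 with Me2N=CH2+ I− should give the ring-B Mannich base of the dimer F3. Heating F3 with 11 and NaOAc in dioxane at 80 °C should generate the ring-B quinone methide, which the single nucleophilic carbon of 11 traps.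

3. Step 5. Ring B may be alkylated at both equivalent free carbons, which would give the symmetrical trimer with two rings C. The fallback sets out from 14 and comes back at 16. Treating 14 with a deficit of Me2N=CH2+ I− should give 3-[(dimethylamino)methyl]butyrylphloroglucinol F4, which acid–base extraction separates from unreacted 14 and from the bis-amine. Heating F4 with 13 and NaOAc in dioxane should give 16, since 13 has only one nucleophilic carbon and cannot over-react.

**Further compounds**

F1 | step 3 | 3,5-diethoxy-6,6-dimethylcyclohexa-2,4-dien-1-one | CCOC1=CC(=O)C(C)(C)C(OCC)=C1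
F2 | step 3 | filicinic acid, 3,5-dihydroxy-4,4-dimethylcyclohexa-2,5-dien-1-one | CC1(C)C(O)=CC(=O)C=C1O
F3 | step 6 | 2-[[3-butanoyl-5-[(dimethylamino)methyl]-2,4,6-trihydroxyphenyl]methyl]-3,5-dihydroxy-4,4-dimethyl-6-propanoylcyclohexa-2,5-dien-1-one | CCCC(=O)c1c(O)c(CN(C)C)c(O)c(CC2=C(O)C(C)(C)C(O)=C(C(=O)CC)C2=O)c1O
F4 | step 5 | 1-[3-[(dimethylamino)methyl]-2,4,6-trihydroxyphenyl]butan-1-one | CCCC(=O)c1c(O)cc(O)c(CN(C)C)c1O
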